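If you repeat this run, the curve to watch is the starting material.

all flasks: starting material 0.40 M

|  | reagent | protic impurity | remark | time |
|---|---|---|---|---|
| Thursday's | 0.54 M | 0.40 M | run made earlier |  |
| north-west | 0.800 M | 0.400 M |  | 3.0 h |
| east | 0.800 M | 0.800 M |  | 3.0 h |

Thursday's run (percent of the starting material charged)

| time / min | starting material / % | isomer of the product / % | target / % |
|---|---|---|---|
| 15.0 | 98.4 | 0.5 | 0 |
| 40.0 | 96.4 | 0.1 | 0.1 |
| 80.0 | 91.2 | 0.2 | 0.1 |
| 120 | 87.3 | 0 | 1.1 |

(readings scatter by 0.5 percentage points)

- candidate steps: starting material + reagent + by-product -> target + 2 by-product; starting material + reagent -> target + by-product; starting material + protic impurity -> quenched substrate; target <-> isomer of the product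
- no earlier run changes the charge of protic impurity; that part of a forecast is a guess

1. which of these there is most of at the end, counted by the starting material in it, north-west (starting material / target / isomer of the product)
2. which of these there is most of at the end, counted by the starting material in it, east (starting material / target / isomer of the product)
3. amount of the one of these that there is most of at the end, in percent of the starting material charged, north-west
4. amount of the one of these that there is most of at the end, in percent of the starting material charged, east

Where did Thursday's loss go? At 120 min the starting material reads 87.3%, a loss of 13 percentage points, while target reads 1.1% and isomer of the product 0%, far less than that loss. The candidate step that feeds neither is the quench by protic impurity, so I book the loss there.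

What do you carry forward? The common logarithm of that last reading, divided by its time, gives 0.0295 h⁻¹. This is the decadic quench slope, the decades of starting material lost per hour at [protic impurity] of 0.40 M. It is a pseudo-first-order constant in powers of ten, with [protic impurity] read as steady.

And north-west? North-west is charged with the same [protic impurity] as Thursday's run, so 3.0 h costs 0.0885 decades, which leaves 81.6%.

East? Decades scale with [protic impurity] if the quench is first order in it, so the loss is 0.177 decades, which leaves 66.5%.

Where is that weak? No earlier run varied [protic impurity], so the scaling is a guess. The target's 1.1%, against a scatter of 0.5 points, may also be the onset of the by-product-driven step, now at higher [reagent]. I still commit to starting material in both flasks.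

Against my figures the forecast, which says “so I shade the values down”, is lower, with starting material at 76% in north-west and starting material at 62% in east.

The flask gives starting material at 81.8% in north-west and starting material at 66.8% in east.

    starting material + reagent + by-product → target + 2 by-product (k = 2.81 × 10⁻⁴ M⁻² s⁻¹)
    starting material + reagent → target + by-product (k = 1.88 × 10⁻⁸ M⁻¹ s⁻¹)
    starting material + protic impurity → quenched substrate (k = 5.14 × 10⁻⁵ M⁻¹ s⁻¹)
    target ⇌ isomer of the product (K = 0.541, k = 3.90 × 10⁻⁶ s⁻¹)

East lies below north-west because of its 0.800 M of protic impurity: with that difference in protic impurity taken away, east stands at 81.8%, not 66.8%. Read backwards, north-west gives a slope of 0.0291 h⁻¹ and east, scaled to 0.40 M, gives 0.0292 h⁻¹, beside the 0.0295 h⁻¹ from Thursday. For the neighbour flask, north-west with [protic impurity] at 0.10 M, the slope gives 95.0%, and that flask holds 95.1% of its starting material.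

(Readings and results are simulated from invented constants; the scatter is artificial.)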